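(The earlier runs and the new flask were computed for an exercise, and the scatter is random.)

The dawn run was short of 3.96 mM of electrophile at its first reading, counting what was neither electrophile nor product, and it was charged with 4 mM of protic impurity.

| setting | midnight | dawn | summer | flask |
|---|---|---|---|---|
| electrophile | 10 mM | 10 mM | 15 mM | 10 mM |
| nucleophile | 3 equiv | 3 equiv | 3 equiv | 3.00 equiv |
| buffer base | 3 equiv | 3 equiv | 3 equiv | 3.00 equiv |
| buffer acid | 0.10 equiv | 0.10 equiv | 0.10 equiv | 0.100 equiv |
| protic impurity | 1 mM | 4 mM | 2 mM | 2.00 mM |
| remark | run made earlier | run made earlier | run made earlier |  |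
| time |  |  |  | 4.0 min |

| run | time / min | electrophile / % | product / % |
|---|---|---|---|
| midnight | 0.250 | 84.5 | 6.2 |
| midnight | 0.667 | 74.3 | 15.3 |
| midnight | 1.33 | 62.7 | 27.7 |
| midnight | 3.00 | 40.8 | 48.4 |
| dawn | 0.417 | 53.2 | 7.2 |
| dawn | 1.00 | 44.7 | 16.3 |
| dawn | 2.00 | 32.4 | 24.0 |
| dawn | 3.00 | 27.1 | 32.4 |
| summer | 0.833 | 60.9 | 24.5 |
| summer | 1.50 | 48.1 | 38.6 |
| summer | 2.50 | 33.1 | 53.9 |
| summer | 3.00 | 28.5 | 59.3 |

(each reading ± 1 percentage point)

1. part of the electrophile that has reacted at 4.0 min
2. pH of the solution at 4.0 min

- the earlier runs do not show the pH; that part of a forecast is a guess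

The midnight run was short of 0.930 mM against 1 mM charged. The summer run was short of 2.19 mM against 2 mM. So read a fast burst: one impurity takes one electrophile and gives no product. That is the early end of your flask. Reckon as if the burst were instant: [electrophile] starts at 8.00 mM, with [nucleophile] at 30.0 mM. Electrophile is then the limiting reagent.

The late end is a second-order step, with rate = k[electrophile][nucleophile]. In the midnight run, from 0.667 min to 3.00 min, the logarithm of the electrophile ratio gives 0.257 min⁻¹. Counting one nucleophile lost per product, [nucleophile] averaged 26.8 mM. Divide, and you read the rate constant k as 0.160 M⁻¹ s⁻¹, with the scatter of those readings.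

Now join the ends. Take both reagents to fall one for one, so keep their difference, the surplus, as 22.0 mM. The ratio [nucleophile]/[electrophile] grows by exp(k × surplus × time). In your flask that factor is 2.32, taking the ratio from 3.75 to 8.71. Then [electrophile] = surplus/(ratio − 1) = 2.85 mM, so your reckoning for c is 71.5%. The runs show no pH, so you have no reckoning for it.

The forecast gives 72%, a little above yours, and pH 7.6, of which it says “This is a guess”.

The flask gives 71.5% and pH 8.02.

    protonated nucleophile ⇌ nucleophile + acid, settled at all times (K = 1.30 × 10⁻⁶ M)
    buffer acid ⇌ buffer base + acid, settled at all times (K = 4.00 × 10⁻⁸ M)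
    electrophile + nucleophile → acid + product + leaving group (k = 0.160 M⁻¹ s⁻¹)
    electrophile + protic impurity → quenched substrate (k = 29.0 M⁻¹ s⁻¹)

Take the neighbouring flask with 1.80 equiv of nucleophile, read at the same 4.00 min. Its impurity charge is the same, so reckon 8.00 mM after the burst again. [Nucleophile] starts at 18.0 mM, so the surplus is 10.0 mM. With the same k, the growth factor is 1.47 and the ratio ends at 3.30. That gives [electrophile] as 4.35 mM, or 43.5% of the charge. The neighbouring flask reaches 56.6% reacted. The largest share of its charge stands as electrophile, at 43.4%, against product at 36.6%.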